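**Retrosynthetic overview**

1. Target 28 ⇒ its C18/C19 acetonide with an axial (8-epi) C17 aldehyde; the last operations are C17 oxidation, base epimerisation at C8 and acetal hydrolysis, and the butenolide ring (C13–C16) is attached preformed through C12–C13 by hydroboration/B-alkyl Suzuki coupling of a C9 vinyl group (C11=C12).
2. The vinyl group comes from a C11 acyl group on C9 and the saturated ring B from a Δ6-octalin; this exposes the key disconnection of C5–C10 and C8–C9 in one auxiliary-controlled intramolecular Diels–Alder reaction of an acyclic (E,E,E)-trienimide (dienophile C9=C10, diene C5=C6–C7=C8, tether C1–C4).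
3. Enabling feature: in ring B (C5–C6–C7–C8–C9–C10) the two bonds to be made flank the C9–C10 edge and are joined on the other side by C5–C6–C7–C8, a cyclohexene [4+2] pattern once C6=C7 is written in; C10 is also the ring-A fusion atom, so ring A (C1–C5, C10) closes in the same event; C9 carries C11 (activating acyl group), C8 is α to the C17 aldehyde (epimerisable) and C4 is an achiral quaternary carbon (gem-dialkyl effect).
4. The triene is assembled around C4 from triethyl methanetricarboxylate (C4, C5, C18, C19), 5-iodopent-1-yne (C1–C3, C9, C10), triethyl 4-phosphonocrotonate (C6–C8, C17), AlMe3 (C20) and methyl chloroformate (C11).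
5. Ring order: rings A and B together (step 11), then the preformed butenolide ring is introduced (step 16).

Key step: step 11

Remark: locants follow labdane numbering (ring A C1–C5/C10, ring B C5–C10, C11–C12 chain on C9, butenolide C13–C16 with O between C15 and C16, C17 on C8, C18/C19 on C4, C20 on C10); the target is the (5S,8S,9R,10S) enantiomer of the SMILES (C4 is not a stereocentre); TBS = tert-butyldimethylsilyl; "isopropylidenedioxy" = C18–O–C(CH3)2–O–C19 (spiro-1,3-dioxane at C4).

**Route**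

Step 1
Reactants: 1 triethyl methanetricarboxylate; 2 5-iodopent-1-yne
Product: 3 triethyl hex-5-yne-1,1,1-tricarboxylate
Conditions: NaH, DMF/toluene 1:1, 0 °C; then 2, 80 °C
Reagents that add atoms: none
Why: Malonate-type SN2 C-alkylation of the soft, weakly basic sodium methanetricarboxylate by the primary iodide leaves the terminal alkyne C–H untouched and creates the future quaternary C4.

Step 2
Reactants: 3 triethyl hex-5-yne-1,1,1-tricarboxylate
Product: 4 2-(hydroxymethyl)-2-(pent-4-yn-1-yl)propane-1,3-diol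
Conditions: LiAlH4, THF, 0 °C → reflux; Fieser work-up
Reagents that add atoms: none
Why: Exhaustive LiAlH4 reduction of the three non-enolisable esters should give the tris(hydroxymethyl) carbon, the alkyne being only deprotonated and not reduced.

Step 3
Reactants: 4 2-(hydroxymethyl)-2-(pent-4-yn-1-yl)propane-1,3-diol
Product: 5 [2,2-dimethyl-5-(pent-4-yn-1-yl)-1,3-dioxan-5-yl]methanol
Conditions: 2,2-dimethoxypropane, p-TsOH·H2O (cat), acetone, rt; Et3N quench
Reagents that add atoms: 2,2-dimethoxypropane, COC(C)(C)OC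
Why: Acid-catalysed acetonide formation (transketalisation) gives the six-membered 1,3-dioxane, and because the three CH2OH arms are equivalent only one mono-acetonide can form, leaving one arm free.

Step 4
Reactants: 5 [2,2-dimethyl-5-(pent-4-yn-1-yl)-1,3-dioxan-5-yl]methanol
Product: 6 2,2-dimethyl-5-(pent-4-yn-1-yl)-1,3-dioxane-5-carbaldehyde
Conditions: Dess–Martin periodinane, CH2Cl2, 0 °C → rt
Reagents that add atoms: none
Why: Dess–Martin oxidation of the neopentyl primary alcohol should stop cleanly at the non-enolisable aldehyde (C5).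

Step 5
Reactants: 6 2,2-dimethyl-5-(pent-4-yn-1-yl)-1,3-dioxane-5-carbaldehyde; 7 triethyl 4-phosphonocrotonate
Product: 8 ethyl (2E,4E)-5-[2,2-dimethyl-5-(pent-4-yn-1-yl)-1,3-dioxan-5-yl]penta-2,4-dienoate
Conditions: 7, LiHMDS, THF, −78 °C; then 6, −78 → 0 °C
Reagents that add atoms: none
Why: Vinylogous Horner–Wadsworth–Emmons olefination of the hindered aldehyde with the stabilised phosphonate anion should give the (E)-C5=C6 bond while the (E)-C7=C8 bond of the reagent is retained.

Step 6
Reactants: 8 ethyl (2E,4E)-5-[2,2-dimethyl-5-(pent-4-yn-1-yl)-1,3-dioxan-5-yl]penta-2,4-dienoate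
Product: 9 (2E,4E)-5-[2,2-dimethyl-5-(pent-4-yn-1-yl)-1,3-dioxan-5-yl]penta-2,4-dien-1-ol
Conditions: DIBAL-H, CH2Cl2, −78 °C; Rochelle salt work-up
Reagents that add atoms: none
Why: DIBAL-H 1,2-reduction of the dienoate at low temperature gives the dienol (C17 at the alcohol level) without conjugate reduction or hydroalumination of the alkyne.

Step 7
Reactants: 9 (2E,4E)-5-[2,2-dimethyl-5-(pent-4-yn-1-yl)-1,3-dioxan-5-yl]penta-2,4-dien-1-ol
Product: 10 tert-butyl({(2E,4E)-5-[2,2-dimethyl-5-(pent-4-yn-1-yl)-1,3-dioxan-5-yl]penta-2,4-dien-1-yl}oxy)dimethylsilane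
Conditions: TBSCl, imidazole, DMF, 0 °C → rt
Reagents that add atoms: tert-butyldimethylsilyl chloride, CC(C)(C)[Si](C)(C)Cl
Why: Standard silyl ether formation protects the primary dienylic alcohol for the organoaluminium, hydride and coupling steps that follow.

Step 8
Reactants: 10 tert-butyl({(2E,4E)-5-[2,2-dimethyl-5-(pent-4-yn-1-yl)-1,3-dioxan-5-yl]penta-2,4-dien-1-yl}oxy)dimethylsilane
Product: 12 methyl (2E)-6-{5-[(1E,3E)-5-(TBS-oxy)penta-1,3-dien-1-yl]-2,2-dimethyl-1,3-dioxan-5-yl}-3-methylhex-2-enoate, via (E)-alkenyldimethylalane 11 (not isolated)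
Conditions: AlMe3, Cp2ZrCl2 (cat), H2O (additive), CH2Cl2, −25 °C; then ClCO2Me, −25 °C → rt
Reagents that add atoms: trimethylaluminium, C[Al](C)C; methyl chloroformate, COC(=O)Cl
Why: Negishi zirconium-catalysed methylalumination adds CH3 (C20) to the internal and Al to the terminal alkyne carbon in syn fashion, and acylation of the alkenylalane by the chloroformate with retention gives the (E)-3-methyl-2-enoate (C20 cis to C11), the water-accelerated low-temperature variant being chosen to spare the acetonide.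

Step 9
Reactants: 12 methyl (2E)-6-{5-[(1E,3E)-5-(TBS-oxy)penta-1,3-dien-1-yl]-2,2-dimethyl-1,3-dioxan-5-yl}-3-methylhex-2-enoate
Product: 13 (2E)-6-{5-[(1E,3E)-5-(TBS-oxy)penta-1,3-dien-1-yl]-2,2-dimethyl-1,3-dioxan-5-yl}-3-methylhex-2-enoic acid
Conditions: LiOH·H2O, THF/MeOH/H2O 3:1:1, 40 °C; then 1 M HCl to pH 4, 0 °C
Reagents that add atoms: none
Why: Saponification of the methyl ester leaves the silyl ether and acetonide intact and cannot change the geometry of the trisubstituted alkene.

Step 10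
Reactants: 13 (2E)-6-{5-[(1E,3E)-5-(TBS-oxy)penta-1,3-dien-1-yl]-2,2-dimethyl-1,3-dioxan-5-yl}-3-methylhex-2-enoic acid; 14 (4R)-4-benzyl-1,3-oxazolidin-2-one
Product: 16 (4R)-4-benzyl-3-[(2E)-6-{5-[(1E,3E)-5-(TBS-oxy)penta-1,3-dien-1-yl]-2,2-dimethyl-1,3-dioxan-5-yl}-3-methylhex-2-enoyl]-1,3-oxazolidin-2-one, via mixed pivalic anhydride 15 (not isolated)
Conditions: PivCl, Et3N, THF, −20 °C; then 14, LiCl, −20 °C → rt
Reagents that add atoms: none
Why: N-acylation of the oxazolidinone through the mixed pivalic anhydride occurs at the less hindered enoyl carbonyl and installs the chelating activating group and chiral controller on C11.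

Step 11
Reactants: 16 (4R)-4-benzyl-3-[(2E)-6-{5-[(1E,3E)-5-(TBS-oxy)penta-1,3-dien-1-yl]-2,2-dimethyl-1,3-dioxan-5-yl}-3-methylhex-2-enoyl]-1,3-oxazolidin-2-one
Product: 17 (4R)-4-benzyl-3-[(5S,8R,9R,10R)-17-(TBS-oxy)-18,19-(isopropylidenedioxy)-12,13,14,15,16-pentanorlabd-6-en-11-oyl]-1,3-oxazolidin-2-one
Conditions: Me2AlCl, CH2Cl2, −30 → 0 °C
Reagents that add atoms: none
Why: Me2AlCl forms a cationic Me2Al+ chelate of the two imide carbonyls, which locks the enoyl unit s-cis and lowers the LUMO of the C9=C10 dienophile so that it undergoes a concerted but asynchronous normal-demand intramolecular [4+2] cycloaddition with the C5=C6–C7=C8 diene. The closest known reaction type is the auxiliary-controlled, Me2AlCl-promoted intramolecular Diels–Alder reaction of (E,E,E)-2,8,10-trienimides to trans-fused bicyclo[4.4.0]decenes. Ring B closes as the cyclohexene of the suprafacial [4+2] event (bonds C5–C10 and C8–C9), and ring A closes in the same transition state as a six-membered carbocycle through the four-carbon tether C1–C4 (type-1 mode, tether exo, chair-like, assisted by the gem-disubstituted C4). C9 and C10 are set by stereospecific transfer of the (E)-dienophile geometry (C20 and C11 cis), C5 relative to C10 by the endo position of the chelated acyl group, which places the tether anti and gives the trans ring fusion, and C8 by the (E)-C7=C8 geometry, which places CH2OTBS cis to C11 (8-epi, corrected in step 19). The absolute sense is set by the (R)-benzyl group, which shields the C9 si face of the chelate so that the diene adds to the re face, giving 5S,9R,10R as required. The step needs endo over exo and re over si selectivity, both secured by the rigid chelate, and site selectivity is not in question because C9=C10 is the only activated alkene.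

Step 12
Reactants: 17 (4R)-4-benzyl-3-[(5S,8R,9R,10R)-17-(TBS-oxy)-18,19-(isopropylidenedioxy)-12,13,14,15,16-pentanorlabd-6-en-11-oyl]-1,3-oxazolidin-2-one
Product: 18 (5S,8R,9R,10R)-17-(TBS-oxy)-18,19-(isopropylidenedioxy)-12,13,14,15,16-pentanorlabd-6-en-11-ol
Conditions: LiBH4, H2O (1 equiv per hydride reagent), Et2O, 0 °C
Reagents that add atoms: none
Why: Reductive cleavage of the N-acyloxazolidinone by LiBH4 at the exocyclic C11 carbonyl gives the primary alcohol and releases the auxiliary without touching a stereocentre.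

Step 13
Reactants: 18 (5S,8R,9R,10R)-17-(TBS-oxy)-18,19-(isopropylidenedioxy)-12,13,14,15,16-pentanorlabd-6-en-11-ol
Product: 19 (5S,8R,9R,10R)-17-(TBS-oxy)-18,19-(isopropylidenedioxy)-12,13,14,15,16-pentanorlabdan-11-ol
Conditions: H2 (1 atm), PtO2 (cat), EtOAc, rt
Reagents that add atoms: none
Why: Catalytic hydrogenation of the cis-disubstituted C6=C7 bond creates no stereocentre, and platinum is chosen because it is less prone than palladium to move the double bond toward C5.

Step 14
Reactants: 19 (5S,8R,9R,10R)-17-(TBS-oxy)-18,19-(isopropylidenedioxy)-12,13,14,15,16-pentanorlabdan-11-ol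
Product: 20 (5S,8R,9R,10R)-17-(TBS-oxy)-18,19-(isopropylidenedioxy)-12,13,14,15,16-pentanorlabdan-11-al
Conditions: Dess–Martin periodinane, CH2Cl2, 0 °C → rt
Reagents that add atoms: none
Why: Dess–Martin oxidation gives the C11 aldehyde under non-basic conditions, and the equatorial C9 substituent is in any case the thermodynamically preferred one.

Step 15
Reactants: 20 (5S,8R,9R,10R)-17-(TBS-oxy)-18,19-(isopropylidenedioxy)-12,13,14,15,16-pentanorlabdan-11-al
Product: 21 (5S,8R,9R,10S)-17-(TBS-oxy)-18,19-(isopropylidenedioxy)-13,14,15,16-tetranorlabd-11-ene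
Conditions: Ph3PCH3Br, KHMDS, THF, 0 °C; then 20, 0 °C → rt
Reagents that add atoms: methyltriphenylphosphonium bromide, C[P+](c1ccccc1)(c1ccccc1)c1ccccc1.[Br-]
Why: Wittig methylenation with the non-stabilised ylide converts the hindered C11 aldehyde into the C11=C12 vinyl group and brings in C12.

Step 16
Reactants: 21 (5S,8R,9R,10S)-17-(TBS-oxy)-18,19-(isopropylidenedioxy)-13,14,15,16-tetranorlabd-11-ene; 22 3-bromofuran-2(5H)-one
Product: 24 (5S,8R,9R,10S)-17-(TBS-oxy)-18,19-(isopropylidenedioxy)labd-13-en-16,15-olide, via B-alkyl-9-BBN adduct 23 (not isolated)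
Conditions: 9-BBN, THF, rt → 40 °C; then 22, PdCl2(dppf) (cat), AsPh3 (cat), Cs2CO3, DMF/H2O, rt
Reagents that add atoms: none
Why: Anti-Markovnikov hydroboration of the monosubstituted alkene puts boron on C12, and B-alkyl Suzuki–Miyaura coupling with the α-bromobutenolide forms the C12–C13 sp3–sp2 bond under mild base without affecting a stereocentre.

Step 17
Reactants: 24 (5S,8R,9R,10S)-17-(TBS-oxy)-18,19-(isopropylidenedioxy)labd-13-en-16,15-olide
Product: 25 (5S,8R,9R,10S)-17-hydroxy-18,19-(isopropylidenedioxy)labd-13-en-16,15-olide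
Conditions: HF·pyridine, pyridine, THF, 0 °C → rt
Reagents that add atoms: none
Why: Fluoride-mediated desilylation under buffered conditions removes the primary TBS ether while the acetonide and the base-sensitive butenolide are retained.

Step 18
Reactants: 25 (5S,8R,9R,10S)-17-hydroxy-18,19-(isopropylidenedioxy)labd-13-en-16,15-olide
Product: 26 (5S,8R,9R,10S)-18,19-(isopropylidenedioxy)-17-oxolabd-13-en-16,15-olide
Conditions: Dess–Martin periodinane, CH2Cl2, 0 °C → rt
Reagents that add atoms: none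
Why: Dess–Martin oxidation of the primary alcohol gives the C17 aldehyde, still axial on C8, without touching the butenolide.

Step 19
Reactants: 26 (5S,8R,9R,10S)-18,19-(isopropylidenedioxy)-17-oxolabd-13-en-16,15-olide
Product: 27 (5S,8S,9R,10S)-18,19-(isopropylidenedioxy)-17-oxolabd-13-en-16,15-olide
Conditions: DBU (cat), CH2Cl2, 0 °C → rt
Reagents that add atoms: none
Why: Base-mediated epimerisation through the aldehyde enolate is under thermodynamic control and should move the formyl group from the axial position (syn-diaxial to the C20 methyl) to the equatorial one, which sets C8 as S while C9 (no longer α to a carbonyl) cannot change.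

Step 20
Reactants: 27 (5S,8S,9R,10S)-18,19-(isopropylidenedioxy)-17-oxolabd-13-en-16,15-olide
Product: 28 (5S,8S,9R,10S)-18,19-dihydroxy-17-oxolabd-13-en-16,15-olide (CNP0332660.1)
Conditions: AcOH/H2O/THF 3:1:1, 40 °C
Reagents that add atoms: none
Why: Mild aqueous acid hydrolysis of the acetonide frees the C18/C19 diol, the aldehyde already being in its stable equatorial configuration and the butenolide being acid-stable.

**Compound list**

1 | triethyl methanetricarboxylate | CCOC(=O)C(C(=O)OCC)C(=O)OCC | starting material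
2 | 5-iodopent-1-yne | C#CCCCI | starting material
3 | triethyl hex-5-yne-1,1,1-tricarboxylate | C#CCCCC(C(=O)OCC)(C(=O)OCC)C(=O)OCC | intermediate
4 | 2-(hydroxymethyl)-2-(pent-4-yn-1-yl)propane-1,3-diol | C#CCCCC(CO)(CO)CO | intermediate
5 | [2,2-dimethyl-5-(pent-4-yn-1-yl)-1,3-dioxan-5-yl]methanol | C#CCCCC1(CO)COC(C)(C)OC1 | intermediate
6 | 2,2-dimethyl-5-(pent-4-yn-1-yl)-1,3-dioxane-5-carbaldehyde | C#CCCCC1(C=O)COC(C)(C)OC1 | intermediate
7 | triethyl 4-phosphonocrotonate [ethyl (2E)-4-(diethoxyphosphoryl)but-2-enoate] | CCOC(=O)/C=C/CP(=O)(OCC)OCC | starting material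
8 | ethyl (2E,4E)-5-[2,2-dimethyl-5-(pent-4-yn-1-yl)-1,3-dioxan-5-yl]penta-2,4-dienoate | C#CCCCC1(/C=C/C=C/C(=O)OCC)COC(C)(C)OC1 | intermediate
9 | (2E,4E)-5-[2,2-dimethyl-5-(pent-4-yn-1-yl)-1,3-dioxan-5-yl]penta-2,4-dien-1-ol | C#CCCCC1(/C=C/C=C/CO)COC(C)(C)OC1 | intermediate
10 | tert-butyl({(2E,4E)-5-[2,2-dimethyl-5-(pent-4-yn-1-yl)-1,3-dioxan-5-yl]penta-2,4-dien-1-yl}oxy)dimethylsilane | C#CCCCC1(/C=C/C=C/CO[Si](C)(C)C(C)(C)C)COC(C)(C)OC1 | intermediate
11 | [(1E)-5-{5-[(1E,3E)-5-(TBS-oxy)penta-1,3-dien-1-yl]-2,2-dimethyl-1,3-dioxan-5-yl}-2-methylpent-1-en-1-yl]dimethylalane (formed in situ) | C[Al](C)/C=C(\C)CCCC1(/C=C/C=C/CO[Si](C)(C)C(C)(C)C)COC(C)(C)OC1 | intermediate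
12 | methyl (2E)-6-{5-[(1E,3E)-5-(TBS-oxy)penta-1,3-dien-1-yl]-2,2-dimethyl-1,3-dioxan-5-yl}-3-methylhex-2-enoate | COC(=O)/C=C(\C)CCCC1(/C=C/C=C/CO[Si](C)(C)C(C)(C)C)COC(C)(C)OC1 | intermediate
13 | (2E)-6-{5-[(1E,3E)-5-(TBS-oxy)penta-1,3-dien-1-yl]-2,2-dimethyl-1,3-dioxan-5-yl}-3-methylhex-2-enoic acid | OC(=O)/C=C(\C)CCCC1(/C=C/C=C/CO[Si](C)(C)C(C)(C)C)COC(C)(C)OC1 | intermediate
14 | (4R)-4-benzyl-1,3-oxazolidin-2-one | O=C1N[C@H](Cc2ccccc2)CO1 | starting material
15 | mixed anhydride of acid 13 with pivalic acid (formed in situ) | CC(C)(C)C(=O)OC(=O)/C=C(\C)CCCC1(/C=C/C=C/CO[Si](C)(C)C(C)(C)C)COC(C)(C)OC1 | intermediate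
16 | (4R)-4-benzyl-3-[(2E)-6-{5-[(1E,3E)-5-(TBS-oxy)penta-1,3-dien-1-yl]-2,2-dimethyl-1,3-dioxan-5-yl}-3-methylhex-2-enoyl]-1,3-oxazolidin-2-one | O=C(/C=C(\C)CCCC1(/C=C/C=C/CO[Si](C)(C)C(C)(C)C)COC(C)(C)OC1)N1C(=O)OC[C@H]1Cc1ccccc1 | intermediate
17 | (4R)-4-benzyl-3-[(5S,8R,9R,10R)-17-(TBS-oxy)-18,19-(isopropylidenedioxy)-12,13,14,15,16-pentanorlabd-6-en-11-oyl]-1,3-oxazolidin-2-one (trans-fused Δ6-octalin; C20 methyl, C11 acyl and C17 on one face, H-5 on the other) | C[C@@]12CCCC3(COC(C)(C)OC3)[C@H]1C=C[C@@H](CO[Si](C)(C)C(C)(C)C)[C@H]2C(=O)N1C(=O)OC[C@H]1Cc1ccccc1 | intermediate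
18 | (5S,8R,9R,10R)-17-(TBS-oxy)-18,19-(isopropylidenedioxy)-12,13,14,15,16-pentanorlabd-6-en-11-ol | C[C@@]12CCCC3(COC(C)(C)OC3)[C@H]1C=C[C@@H](CO[Si](C)(C)C(C)(C)C)[C@H]2CO | intermediate
19 | (5S,8R,9R,10R)-17-(TBS-oxy)-18,19-(isopropylidenedioxy)-12,13,14,15,16-pentanorlabdan-11-ol | C[C@@]12CCCC3(COC(C)(C)OC3)[C@H]1CC[C@@H](CO[Si](C)(C)C(C)(C)C)[C@H]2CO | intermediate
20 | (5S,8R,9R,10R)-17-(TBS-oxy)-18,19-(isopropylidenedioxy)-12,13,14,15,16-pentanorlabdan-11-al | C[C@@]12CCCC3(COC(C)(C)OC3)[C@H]1CC[C@@H](CO[Si](C)(C)C(C)(C)C)[C@H]2C=O | intermediate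
21 | (5S,8R,9R,10S)-17-(TBS-oxy)-18,19-(isopropylidenedioxy)-13,14,15,16-tetranorlabd-11-ene (C9 vinyl compound) | C[C@@]12CCCC3(COC(C)(C)OC3)[C@H]1CC[C@@H](CO[Si](C)(C)C(C)(C)C)[C@H]2C=C | intermediate
22 | 3-bromofuran-2(5H)-one | O=C1OCC=C1Br | starting material
23 | 9-[(5S,8R,9R,10S)-17-(TBS-oxy)-18,19-(isopropylidenedioxy)-13,14,15,16-tetranorlabdan-12-yl]-9-borabicyclo[3.3.1]nonane (formed in situ) | C[C@@]12CCCC3(COC(C)(C)OC3)[C@H]1CC[C@@H](CO[Si](C)(C)C(C)(C)C)[C@H]2CCB1C2CCCC1CCC2 | intermediate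
24 | (5S,8R,9R,10S)-17-(TBS-oxy)-18,19-(isopropylidenedioxy)labd-13-en-16,15-olide | C[C@@]12CCCC3(COC(C)(C)OC3)[C@H]1CC[C@@H](CO[Si](C)(C)C(C)(C)C)[C@H]2CCC1=CCOC1=O | intermediate
25 | (5S,8R,9R,10S)-17-hydroxy-18,19-(isopropylidenedioxy)labd-13-en-16,15-olide | C[C@@]12CCCC3(COC(C)(C)OC3)[C@H]1CC[C@@H](CO)[C@H]2CCC1=CCOC1=O | intermediate
26 | (5S,8R,9R,10S)-18,19-(isopropylidenedioxy)-17-oxolabd-13-en-16,15-olide (8-epi, axial CHO) | C[C@@]12CCCC3(COC(C)(C)OC3)[C@H]1CC[C@@H](C=O)[C@H]2CCC1=CCOC1=O | intermediate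
27 | (5S,8S,9R,10S)-18,19-(isopropylidenedioxy)-17-oxolabd-13-en-16,15-olide | C[C@@]12CCCC3(COC(C)(C)OC3)[C@H]1CC[C@H](C=O)[C@H]2CCC1=CCOC1=O | intermediate
28 | (5S,8S,9R,10S)-18,19-dihydroxy-17-oxolabd-13-en-16,15-olide = (1R,2S,4aS,8aS)-5,5-bis(hydroxymethyl)-8a-methyl-1-[2-(2-oxo-2,5-dihydrofuran-3-yl)ethyl]decahydronaphthalene-2-carbaldehyde | C[C@@]12CCCC(CO)(CO)[C@H]1CC[C@H](C=O)[C@H]2CCC1=CCOC1=O | target

**Step count and risks**

Total step count: 20. Longest linear sequence: 20 steps (1 → 28); all other building blocks are used as purchased.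

Steps most likely to fail:

Step 11. Bond formation at the fully substituted C10 next to the neopentyl diene terminus C5 may be slow. At the temperature then required, Me2AlCl could cleave the acetonide or ionise the dienyl silyl ether, and endo and facial control by the chelate could erode. The fallback replaces auxiliary control and the stoichiometric aluminium Lewis acid by catalyst control under a mild chelating Lewis acid. It sets out from acid 13: acylation of 1,3-oxazolidin-2-one by the mixed-anhydride protocol of step 10 should give the achiral trienimide F1. A bis(oxazoline)copper(II)-catalysed intramolecular Diels–Alder reaction, [Cu((S,S)-t-Bu-box)](SbF6)2 (cat) in CH2Cl2 at rt, should then give the N-acyloxazolidinone cycloadduct F2. The square-planar chelate model places the diene on the C9 re face for this ligand antipode. LiBH4/H2O reduction as in step 12 comes back to the route at 18.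

Step 16. The α-bromobutenolide may decompose under the aqueous base (γ-deprotonation, lactone opening), and slow transmetalation of the hindered alkylborane may lead to protodeboronation or β-hydride elimination. The fallback is a base-free Negishi coupling setting out from 21. Hydroboration with 9-BBN followed by NaOH/H2O2 should give the primary alcohol F4. I2, PPh3 and imidazole in CH2Cl2 convert it into the primary iodide F5. Zinc insertion (Zn dust, LiCl, THF) gives the alkylzinc iodide F6, which is coupled without isolation with 22 under Pd2(dba)3/SPhos in THF at rt, coming back to the route at 24.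

Step 12. Hydride may attack the endocyclic carbamate carbonyl, because the C11 carbonyl is shielded by the quaternary C10 and the cis C8 substituent; this would open the auxiliary ring to a hydroxyethyl amide. The fallback is a two-stage cleavage setting out from 17. Lithium hydroperoxide (LiOH, H2O2, THF/H2O, 0 °C), which is selective for the exocyclic carbonyl, should give the carboxylic acid F3. LiAlH4 in THF at 0 °C reduces it to the alcohol, coming back to the route at 18.

Further compounds
F1 | step 11 | 3-[(2E)-6-{5-[(1E,3E)-5-(TBS-oxy)penta-1,3-dien-1-yl]-2,2-dimethyl-1,3-dioxan-5-yl}-3-methylhex-2-enoyl]-1,3-oxazolidin-2-one | O=C(/C=C(\C)CCCC1(/C=C/C=C/CO[Si](C)(C)C(C)(C)C)COC(C)(C)OC1)N1CCOC1=O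
F2 | step 11 | 3-[(5S,8R,9R,10R)-17-(TBS-oxy)-18,19-(isopropylidenedioxy)-12,13,14,15,16-pentanorlabd-6-en-11-oyl]-1,3-oxazolidin-2-one | C[C@@]12CCCC3(COC(C)(C)OC3)[C@H]1C=C[C@@H](CO[Si](C)(C)C(C)(C)C)[C@H]2C(=O)N1CCOC1=O
F3 | step 12 | (5S,8R,9R,10R)-17-(TBS-oxy)-18,19-(isopropylidenedioxy)-12,13,14,15,16-pentanorlabd-6-en-11-oic acid | C[C@@]12CCCC3(COC(C)(C)OC3)[C@H]1C=C[C@@H](CO[Si](C)(C)C(C)(C)C)[C@H]2C(O)=O
F4 | step 16 | (5S,8R,9R,10S)-17-(TBS-oxy)-18,19-(isopropylidenedioxy)-13,14,15,16-tetranorlabdan-12-ol | C[C@@]12CCCC3(COC(C)(C)OC3)[C@H]1CC[C@@H](CO[Si](C)(C)C(C)(C)C)[C@H]2CCO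
F5 | step 16 | (5S,8R,9R,10S)-12-iodo-17-(TBS-oxy)-18,19-(isopropylidenedioxy)-13,14,15,16-tetranorlabdane | C[C@@]12CCCC3(COC(C)(C)OC3)[C@H]1CC[C@@H](CO[Si](C)(C)C(C)(C)C)[C@H]2CCI
F6 | step 16 | [(5S,8R,9R,10S)-17-(TBS-oxy)-18,19-(isopropylidenedioxy)-13,14,15,16-tetranorlabdan-12-yl]zinc iodide | C[C@@]12CCCC3(COC(C)(C)OC3)[C@H]1CC[C@@H](CO[Si](C)(C)C(C)(C)C)[C@H]2CC[Zn]I
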